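**Retrosynthetic overview**

1. The strategy rests on ring B (the pendant aryl ring). Its oxygens on C2' and C4' are 1,3-related former carbonyl carbons, C3' between them carries a differently masked oxygen, C1' (bonded to chroman C3) and C5' (bearing the 1,1-dimethylallyl group) carry the carbon substituents, and the single unsubstituted carbon C6' bridges C1' and C5'.
2. Key disconnection: both bonds to C6' (C1'–C6' and C5'–C6') are cut, giving an acyclic 2-(methoxymethoxy)-1,3-diketone (C1'–C5') and one carbon from N,N-dimethylformamide dimethyl acetal. After ring closure, the two new phenols are methylated and both MOM groups are removed.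
3. The diketone comes from an aldol addition/oxidation at C2'–C3' between a chroman-3-ylacetaldehyde and an α-MOM-oxy ketone (mesityl oxide plus vinyl Grignard reagent, then Rubottom oxidation).
4. The aldehyde comes from an asymmetric intramolecular Stetter reaction of a salicylaldehyde-derived enoate, which sets C3 and closes pyran ring C, followed by removal of the C4 oxygen.
5. Ring order: A (purchased with 2,4-dihydroxybenzaldehyde), then C (Stetter reaction), then B ([5+1] closure, last).

Key step: step 12

Assumption: the sense of induction of the triazolium carbene catalyst is not derived here; the antipode of the aminoindanol-derived precatalyst that gives the (3S)-chromanone is taken (both aminoindanol enantiomers are available).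

**Route**

Step 1
Reactants: 1 2,4-dihydroxybenzaldehyde
Product: 2 2-hydroxy-4-(methoxymethoxy)benzaldehyde
Conditions: MOMCl (1.05 equiv), K2CO3, acetone, 0 → 23 °C
Reagents that add atoms: chloromethyl methyl ether, COCCl
Why: Williamson-type O-alkylation; the 2-OH is held in a hydrogen bond to the formyl group and is the weaker nucleophile, so the 4-OH should be protected selectively.

Step 2
Reactants: 2 2-hydroxy-4-(methoxymethoxy)benzaldehyde; 3 methyl (E)-4-bromobut-2-enoate
Product: 4 methyl (E)-4-[2-formyl-5-(methoxymethoxy)phenoxy]but-2-enoate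
Conditions: K2CO3, DMF, 23 °C
Reagents that add atoms: none
Why: Williamson ether synthesis; the remaining phenoxide displaces the primary allylic bromide by SN2 without touching the aldehyde or the enoate.

Step 3
Reactants: 4 methyl (E)-4-[2-formyl-5-(methoxymethoxy)phenoxy]but-2-enoate
Product: 5 methyl 2-[(3S)-7-(methoxymethoxy)-4-oxo-3,4-dihydro-2H-chromen-3-yl]acetate
Conditions: aminoindanol-derived N-pentafluorophenyl triazolium tetrafluoroborate (10 mol%), KN(SiMe3)2 (10 mol%), toluene, 23 °C
Reagents that add atoms: none
Why: Asymmetric intramolecular Stetter reaction: the triazolylidene carbene turns the aldehyde into an acyl-anion equivalent that adds 6-exo-trig to the enoate β-carbon and closes ring C, the aminoindanol backbone shields one face of the acceptor so that C3 is formed as S (catalyst control), and the substoichiometric base should leave the new α-stereocentre unepimerised.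

Step 4
Reactants: 5 methyl 2-[(3S)-7-(methoxymethoxy)-4-oxo-3,4-dihydro-2H-chromen-3-yl]acetate
Product: 6 (3S)-3-(2-hydroxyethyl)-7-(methoxymethoxy)chroman-4-ol (mixture of C4 epimers)
Conditions: LiAlH4, THF, −20 → 0 °C; then H2O
Reagents that add atoms: none
Why: LiAlH4 reduction of ketone and ester under non-enolising conditions keeps C3 intact; the new C4 carbinol centre is left unassigned because it is deleted in the next step.

Step 5
Reactants: 6 (3S)-3-(2-hydroxyethyl)-7-(methoxymethoxy)chroman-4-ol
Product: 7 2-[(3S)-7-(methoxymethoxy)chroman-3-yl]ethanol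
Conditions: H2 (3 atm), 10% Pd/C, EtOAc–AcOH (10:1), 23 °C
Reagents that add atoms: none
Why: Catalytic hydrogenolysis of the benzylic C4–O bond, which is activated by the para MOM-oxy group and the ortho ring oxygen; the primary alcohol, the MOM ether and C3 should not be affected, and a cyclic benzylic ether formed in passing would be cleaved to the same product.

Step 6
Reactants: 7 2-[(3S)-7-(methoxymethoxy)chroman-3-yl]ethanol
Product: 8 2-[(3S)-7-(methoxymethoxy)chroman-3-yl]acetaldehyde
Conditions: Dess–Martin periodinane (1.2 equiv), CH2Cl2, 0 → 23 °C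
Reagents that add atoms: none
Why: Dess–Martin oxidation takes the primary alcohol to the aldehyde without over-oxidation under nearly neutral conditions; C3 is β to the new carbonyl and cannot epimerise.

Step 7
Reactants: 9 mesityl oxide (4-methylpent-3-en-2-one); 10 vinylmagnesium bromide
Product: 11 4,4-dimethylhex-5-en-2-one
Conditions: CuI (10 mol%), THF, −20 → 0 °C; then 1 M HCl
Reagents that add atoms: none
Why: Copper-catalysed conjugate addition of the vinyl Grignard reagent to the β,β-disubstituted enone creates the quaternary carbon of the 1,1-dimethylallyl group.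

Step 8
Reactants: 11 4,4-dimethylhex-5-en-2-one
Product: 14 1-hydroxy-4,4-dimethylhex-5-en-2-one, via silyl enol ether 12 (not isolated), via silyloxy ketone 13 (not isolated)
Conditions: LiN(iPr)2, THF, −78 °C, then Me3SiCl; mCPBA (1.0 equiv), CH2Cl2, −20 → 0 °C; 1 M HCl–THF, 0 °C
Reagents that add atoms: 3-chloroperbenzoic acid, OOC(=O)c1cccc(Cl)c1
Why: Rubottom oxidation: kinetic deprotonation takes place at the methyl group (the methylene is neopentyl), the electron-rich silyl enol ether is epoxidised much faster than the hindered monosubstituted vinyl group, and silyl migration followed by acid hydrolysis gives the hydroxymethyl ketone.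

Step 9
Reactants: 14 1-hydroxy-4,4-dimethylhex-5-en-2-one
Product: 15 1-(methoxymethoxy)-4,4-dimethylhex-5-en-2-one
Conditions: MOMCl, i-Pr2NEt, CH2Cl2, 0 → 23 °C
Reagents that add atoms: chloromethyl methyl ether, COCCl
Why: Standard O-alkylation of the primary alcohol with the chloromethyl ether and a hindered amine base; an acetal is chosen because, unlike a silyl or acyl group, it cannot migrate to the neighbouring phenoxides formed in step 12.

Step 10
Reactants: 15 1-(methoxymethoxy)-4,4-dimethylhex-5-en-2-one; 8 2-[(3S)-7-(methoxymethoxy)chroman-3-yl]acetaldehyde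
Product: 16 2-hydroxy-3-(methoxymethoxy)-6,6-dimethyl-1-[(3S)-7-(methoxymethoxy)chroman-3-yl]oct-7-en-4-one (diastereomer mixture at C2 and C3 of the chain)
Conditions: LiN(iPr)2, THF, −78 °C, 15 then 8; AcOH, −78 °C
Reagents that add atoms: none
Why: Directed (crossed) aldol addition: LiN(iPr)2 removes a proton from the MOM-oxy methylene (chelation-assisted; the other α-carbon is neopentyl) and the preformed lithium enolate adds to the aldehyde at −78 °C; the two new stereocentres are not controlled because both are erased later by oxidation and enolisation.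

Step 11
Reactants: 16 2-hydroxy-3-(methoxymethoxy)-6,6-dimethyl-1-[(3S)-7-(methoxymethoxy)chroman-3-yl]oct-7-en-4-one
Product: 17 3-(methoxymethoxy)-6,6-dimethyl-1-[(3S)-7-(methoxymethoxy)chroman-3-yl]oct-7-ene-2,4-dione (C3 of the chain enolisable, unassigned)
Conditions: 2-iodoxybenzoic acid (IBX, 1.5 equiv), DMSO, 23 °C
Reagents that add atoms: none
Why: IBX oxidation of a β-hydroxy ketone to the 1,3-diketone, chosen because it should stop at the diketone and not oxidise further at the doubly activated C3'.

Step 12
Reactants: 17 3-(methoxymethoxy)-6,6-dimethyl-1-[(3S)-7-(methoxymethoxy)chroman-3-yl]oct-7-ene-2,4-dione; 18 N,N-dimethylformamide dimethyl acetal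
Product: 20 (3S)-3-[2,4-dihydroxy-3-(methoxymethoxy)-5-(2-methylbut-3-en-2-yl)phenyl]-7-(methoxymethoxy)chroman, via enaminone 19 (not isolated)
Conditions: LiN(iPr)2 (2.1 equiv), THF, −78 → 0 °C; 18 (1.05 equiv), 0 → 23 °C; LiN(iPr)2 (2.3 equiv), −78 → 23 °C; AcOH, then H2O
Reagents that add atoms: none
Why: Proposed new method: two equivalents of LiN(iPr)2 turn 17 into its 1,3-dianion, whose terminal carbon C1' (the less hindered flank; reaction through C5' would lead to the same arene) displaces methoxide from the amide acetal and, after loss of the second methoxide, gives enaminone 19 as its C3' enolate; further base then generates the C5' carbanion, which adds to the aminomethylene carbon C6', dimethylamide is expelled and the cyclohexenedione tautomerises to the resorcinol dianion. The closest known reactions are the terminal C-acylation of 1,3-diketone dianions, the addition–elimination of carbanions on enaminones and the aldol aromatisation of 3,5-dioxo carbonyl chains to resorcinols. Ring B closes in a 6-endo-trig attack of C5' on C6' (equally a 6π-electrocyclisation of the dioxido triene) that aromatisation makes irreversible. No stereocentre is formed, and C3 of the chroman, β to the nearest carbonyl and not enolisable, stays S. The step needs C–C bond formation at the flanking methylenes although the C3'–H is far more acidic, and C- over O-closure; the first is secured by offering the acetal to the preformed dianion (under thermal conditions the diketonate would take the reagent at oxygen or the neutral enaminone would close to a 4-pyranone), the second by the carbanionic C5' and by lithium chelation between the C3' MOM ether and both enolate oxygens, which holds C1' and C5' on the same side. The acetal on O3' cannot migrate, so the two carbonyl oxygens appear as free phenols at C2' and C4' and O3' stays protected.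

Step 13
Reactants: 20 (3S)-3-[2,4-dihydroxy-3-(methoxymethoxy)-5-(2-methylbut-3-en-2-yl)phenyl]-7-(methoxymethoxy)chroman
Product: 21 (3S)-3-[2,4-dimethoxy-3-(methoxymethoxy)-5-(2-methylbut-3-en-2-yl)phenyl]-7-(methoxymethoxy)chroman
Conditions: MeI (excess), Cs2CO3, DMF, 23 → 40 °C
Reagents that add atoms: iodomethane, CI
Why: Williamson O-methylation of the two phenols, the only acidic OH groups; no ring position ortho or para to them is free, so C-alkylation is not expected, and the small electrophile should tolerate the flanking substituents.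

Step 14
Reactants: 21 (3S)-3-[2,4-dimethoxy-3-(methoxymethoxy)-5-(2-methylbut-3-en-2-yl)phenyl]-7-(methoxymethoxy)chroman
Product: 22 (3S)-3-[3-hydroxy-2,4-dimethoxy-5-(2-methylbut-3-en-2-yl)phenyl]chroman-7-ol (CNP0305994.1)
Conditions: HCl (cat.), MeOH, 23 → 40 °C
Reagents that add atoms: none
Why: Acid-catalysed acetal cleavage (transacetalisation to dimethoxymethane) frees O7 and O3' together; dilute HCl in methanol should leave the aryl methyl ethers and the 1,1-dimethylallyl group alone, since no free phenol sits ortho to it.

**Compound list**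

1 | 2,4-dihydroxybenzaldehyde | O=Cc1ccc(O)cc1O | starting material
2 | 2-hydroxy-4-(methoxymethoxy)benzaldehyde | COCOc1ccc(C=O)c(O)c1 | intermediate
3 | methyl (E)-4-bromobut-2-enoate | COC(=O)/C=C/CBr | starting material
4 | methyl (E)-4-[2-formyl-5-(methoxymethoxy)phenoxy]but-2-enoate | COC(=O)/C=C/COc1cc(OCOC)ccc1C=O | intermediate
5 | methyl 2-[(3S)-7-(methoxymethoxy)-4-oxo-3,4-dihydro-2H-chromen-3-yl]acetate | COC(=O)C[C@H]1COc2cc(OCOC)ccc2C1=O | intermediate
6 | (3S)-3-(2-hydroxyethyl)-7-(methoxymethoxy)chroman-4-ol, C4 epimer mixture | OCC[C@H]1COc2cc(OCOC)ccc2C1O | intermediate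
7 | 2-[(3S)-7-(methoxymethoxy)chroman-3-yl]ethanol | OCC[C@H]1COc2cc(OCOC)ccc2C1 | intermediate
8 | 2-[(3S)-7-(methoxymethoxy)chroman-3-yl]acetaldehyde | O=CC[C@H]1COc2cc(OCOC)ccc2C1 | intermediate
9 | mesityl oxide (4-methylpent-3-en-2-one) | CC(C)=CC(C)=O | starting material
10 | vinylmagnesium bromide | C=C[Mg]Br | starting material
11 | 4,4-dimethylhex-5-en-2-one | CC(=O)CC(C)(C)C=C | intermediate
12 | 4,4-dimethyl-2-(trimethylsilyloxy)hexa-1,5-diene (not isolated) | C=CC(C)(C)CC(=C)O[Si](C)(C)C | intermediate
13 | 4,4-dimethyl-1-(trimethylsilyloxy)hex-5-en-2-one (not isolated) | C=CC(C)(C)CC(=O)CO[Si](C)(C)C | intermediate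
14 | 1-hydroxy-4,4-dimethylhex-5-en-2-one | C=CC(C)(C)CC(=O)CO | intermediate
15 | 1-(methoxymethoxy)-4,4-dimethylhex-5-en-2-one | C=CC(C)(C)CC(=O)COCOC | intermediate
16 | 2-hydroxy-3-(methoxymethoxy)-6,6-dimethyl-1-[(3S)-7-(methoxymethoxy)chroman-3-yl]oct-7-en-4-one, diastereomer mixture | C=CC(C)(C)CC(=O)C(OCOC)C(O)C[C@H]1COc2cc(OCOC)ccc2C1 | intermediate
17 | 3-(methoxymethoxy)-6,6-dimethyl-1-[(3S)-7-(methoxymethoxy)chroman-3-yl]oct-7-ene-2,4-dione | C=CC(C)(C)CC(=O)C(OCOC)C(=O)C[C@H]1COc2cc(OCOC)ccc2C1 | intermediate
18 | N,N-dimethylformamide dimethyl acetal | COC(OC)N(C)C | starting material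
19 | (1E)-1-(dimethylamino)-4-(methoxymethoxy)-7,7-dimethyl-2-[(3S)-7-(methoxymethoxy)chroman-3-yl]nona-1,8-diene-3,5-dione (not isolated) | C=CC(C)(C)CC(=O)C(OCOC)C(=O)/C(=C/N(C)C)[C@H]1COc2cc(OCOC)ccc2C1 | intermediate
20 | (3S)-3-[2,4-dihydroxy-3-(methoxymethoxy)-5-(2-methylbut-3-en-2-yl)phenyl]-7-(methoxymethoxy)chroman | C=CC(C)(C)c1cc([C@H]2COc3cc(OCOC)ccc3C2)c(O)c(OCOC)c1O | intermediate
21 | (3S)-3-[2,4-dimethoxy-3-(methoxymethoxy)-5-(2-methylbut-3-en-2-yl)phenyl]-7-(methoxymethoxy)chroman | C=CC(C)(C)c1cc([C@H]2COc3cc(OCOC)ccc3C2)c(OC)c(OCOC)c1OC | intermediate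
22 | (3S)-3-[3-hydroxy-2,4-dimethoxy-5-(2-methylbut-3-en-2-yl)phenyl]chroman-7-ol | C=CC(C)(C)c1cc([C@H]2COc3cc(O)ccc3C2)c(OC)c(O)c1OC | target

**Step count**

Total: 14 steps. Longest linear sequence: 11 steps (steps 1–6 and 10–14).

**Steps most likely to fail**

Step 12 (the proposed new method). The dianion may not take up the amide acetal at carbon, or the enaminone anion may close through oxygen or stall before the C5'–C6' bond forms. The fallback uses known chemistry and sets out from 17. The dianion (LiN(iPr)2, 2.2 equiv, THF, −78 → 0 °C) is C-formylated at its terminal carbon with ethyl formate, a known acylation of diketone dianions, to give the 3,5-dioxo aldehyde 4-(methoxymethoxy)-7,7-dimethyl-2-[(3S)-7-(methoxymethoxy)chroman-3-yl]-3,5-dioxonon-8-enal F1, handled as its hydroxymethylene tautomer. This triketide-type chain should then undergo the known intramolecular aldol condensation and aromatisation under mild base (K2CO3, aqueous MeOH, 23 °C), C5' attacking the formyl carbon, and the route is rejoined at 20.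

Step 3. Carbene addition to the electron-rich para-alkoxy aldehyde may be slow, and the enantiomeric purity may erode through incomplete facial control or base-mediated epimerisation at C3. The fallback sets out from 4. Stetter cyclisation with an achiral thiazolium salt (3-benzyl-5-(2-hydroxyethyl)-4-methylthiazolium chloride, Et3N, dioxane, 70 °C) gives racemic methyl 2-[7-(methoxymethoxy)-4-oxochroman-3-yl]acetate F2. C3 is then set by dynamic kinetic resolution in an asymmetric transfer hydrogenation (RuCl(TsDPEN)(p-cymene), ligand antipode chosen for the 4S carbinol, HCO2H–Et3N, 40 °C), in which the amine racemises the unreacted ketone through its enol while one enantiomer is reduced. This should give the cis-hydroxy ester methyl 2-[(3S,4S)-4-hydroxy-7-(methoxymethoxy)chroman-3-yl]acetate F3. LiAlH4 reduces it (or its γ-lactone) to the (3S,4S)-diol, a single C4 epimer of 6, where the route is rejoined.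

Step 10. Ketone 15 may be deprotonated on the neopentyl side, or proton transfer from the enolisable aldehyde may compete with addition. The fallback sets out from 11 (with 8) and makes steps 8 and 9 unnecessary. The kinetic lithium enolate of methyl ketone 11, whose deprotonation at the methyl group is unambiguous, is added to 8 to give the aldol 2-hydroxy-6,6-dimethyl-1-[(3S)-7-(methoxymethoxy)chroman-3-yl]oct-7-en-4-one F4. IBX oxidation gives 6,6-dimethyl-1-[(3S)-7-(methoxymethoxy)chroman-3-yl]oct-7-ene-2,4-dione F5. Its potassium enolate (KN(SiMe3)2, THF, −78 °C) is hydroxylated at the central carbon with 2-(phenylsulfonyl)-3-phenyloxaziridine to give 3-hydroxy-6,6-dimethyl-1-[(3S)-7-(methoxymethoxy)chroman-3-yl]oct-7-ene-2,4-dione F6. MOMCl and i-Pr2NEt then give 17, where the route is rejoined.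

**Further compounds**

F1 | step 12 | 4-(methoxymethoxy)-7,7-dimethyl-2-[(3S)-7-(methoxymethoxy)chroman-3-yl]-3,5-dioxonon-8-enal | C=CC(C)(C)CC(=O)C(OCOC)C(=O)C(C=O)[C@H]1COc2cc(OCOC)ccc2C1
F2 | step 3 | methyl 2-[7-(methoxymethoxy)-4-oxochroman-3-yl]acetate (racemic) | COC(=O)CC1COc2cc(OCOC)ccc2C1=O
F3 | step 3 | methyl 2-[(3S,4S)-4-hydroxy-7-(methoxymethoxy)chroman-3-yl]acetate | COC(=O)C[C@H]1COc2cc(OCOC)ccc2[C@H]1O
F4 | step 10 | 2-hydroxy-6,6-dimethyl-1-[(3S)-7-(methoxymethoxy)chroman-3-yl]oct-7-en-4-one | C=CC(C)(C)CC(=O)CC(O)C[C@H]1COc2cc(OCOC)ccc2C1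
F5 | step 10 | 6,6-dimethyl-1-[(3S)-7-(methoxymethoxy)chroman-3-yl]oct-7-ene-2,4-dione | C=CC(C)(C)CC(=O)CC(=O)C[C@H]1COc2cc(OCOC)ccc2C1
F6 | step 10 | 3-hydroxy-6,6-dimethyl-1-[(3S)-7-(methoxymethoxy)chroman-3-yl]oct-7-ene-2,4-dione | C=CC(C)(C)CC(=O)C(O)C(=O)C[C@H]1COc2cc(OCOC)ccc2C1
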